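**Retrosynthetic overview**
1. Feature: each of the two identical arms is a tetrahydrofuran (O1, C2–C5). C2 carries a 2,4-dioxygenated aryl donor, C4 an aroyl acceptor and C5 a 4-oxygenated aryl; the C2 and C5 aryl groups are cis and the C2/C3 substituents are cis. O1–C5 is therefore the C=O group of 4-(benzyloxy)benzaldehyde, and C2–C3–C4 is a trans donor–acceptor cyclopropane.
2. Disconnection 1: fifteen O-benzyl groups, then the CL–C8 and CL–C6 bonds between the linker methines CL and ring A of (+)-afzelechin. These bonds are made by invertive Friedel–Crafts opening of an aroylcyclopropane C3–C4–CL. The open CL cation is avoided because the C2 aryl shields one of its faces, so the arene would enter from the C4 side and give the linker epimer.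
3. Disconnection 2: C4–CL (enolate alkylation), CL–aryl (Grignard addition to the C3 aldehyde) and the auxiliary C4 ester, which is lost as CO2 while C4 settles trans to C3 and C5.
4. Disconnection 3 (key): O1–C2 with inversion and C4–C5, by Lewis-acid (3+2) annulation of the cyclopropane keto ester with the aldehyde. The cyclopropane comes from an organocatalytic Michael-initiated ring closure of the cinnamaldehyde with the α-bromo β-keto ester. This avoids carbene transfer to an electron-rich 1,2-disubstituted styrene, where reactivity is poor and dihydrofurans form.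
5. Ring order: cyclopropane, tetrahydrofuran, fused cyclopropane (opened again in the coupling). The chroman of afzelechin is bought.

Key step: step 9

Remark: locants are O1, C2 (2,4-dioxygenated aryl), C3 (side chain), C4 (aroyl), C5 (4-oxygenated aryl) and CL (linker methine). The cyclopropane keto esters are drawn as the C1 epimer with aroyl cis to the C3 substituent; the other C1 epimer can be carried along, because C1 becomes a planar enolate carbon in the key step. (+)-Afzelechin and 4-(benzyloxy)phenylmagnesium bromide are taken as purchasable.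

Step 1
Reactants: 1 2,4-dihydroxybenzaldehyde
Product: 2 2,4-bis(benzyloxy)benzaldehyde
Conditions: BnBr (2.4 equiv), K2CO3, DMF, 60 °C
Reagents that add atoms: benzyl bromide, BrCc1ccccc1
Why: Williamson ether synthesis in which both phenoxides, including the hydrogen-bonded 2-OH, are alkylated in warm DMF and no stereocentre is involved.

Step 2
Reactants: 2 2,4-bis(benzyloxy)benzaldehyde
Product: 3 (E)-3-[2,4-bis(benzyloxy)phenyl]prop-2-enal
Conditions: Ph3P=CHCHO (1.1 equiv), toluene, 80 °C
Reagents that add atoms: (triphenylphosphoranylidene)acetaldehyde, O=CC=P(c1ccccc1)(c1ccccc1)c1ccccc1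
Why: Wittig olefination in which the stabilised formyl ylide gives the (E)-alkene selectively and near-stoichiometric ylide limits a second homologation of the enal.

Step 3
Reactants: 4 2',4'-dihydroxyacetophenone
Product: 5 2',4'-bis(benzyloxy)acetophenone
Conditions: BnBr (2.5 equiv), K2CO3, DMF, 80 °C
Reagents that add atoms: benzyl bromide, BrCc1ccccc1
Why: Williamson ether synthesis, run warm so that the chelated 2'-OH is also alkylated.

Step 4
Reactants: 5 2',4'-bis(benzyloxy)acetophenone
Product: 6 allyl 3-[2,4-bis(benzyloxy)phenyl]-3-oxopropanoate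
Conditions: NaH (2.2 equiv), (CH2=CHCH2O)2CO, THF, reflux; aq. HCl
Reagents that add atoms: diallyl carbonate, C=CCOC(=O)OCC=C
Why: Crossed Claisen condensation (C-acylation of the methyl ketone enolate by a carbonate), driven by irreversible deprotonation of the β-keto ester formed.

Step 5
Reactants: 6 allyl 3-[2,4-bis(benzyloxy)phenyl]-3-oxopropanoate
Product: 7 allyl 2-bromo-3-[2,4-bis(benzyloxy)phenyl]-3-oxopropanoate (racemic)
Conditions: NBS (1.0 equiv), Mg(ClO4)2 (10 mol%), MeCN, 0 °C
Reagents that add atoms: N-bromosuccinimide, O=C1CCC(=O)N1Br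
Why: Electrophilic α-bromination of a β-keto ester, in which the Mg(ClO4)2-bound enol takes up bromine faster than the acyl-deactivated arene or the allyl group, and the racemic centre is of no consequence because it is deprotonated in step 6.

Step 6
Reactants: 3 (E)-3-[2,4-bis(benzyloxy)phenyl]prop-2-enal; 7 allyl 2-bromo-3-[2,4-bis(benzyloxy)phenyl]-3-oxopropanoate
Product: 8 allyl (1R,2S,3R)-1-[2,4-bis(benzyloxy)benzoyl]-2-[2,4-bis(benzyloxy)phenyl]-3-formylcyclopropane-1-carboxylate
Conditions: (S)-2-[diphenyl(trimethylsilyloxy)methyl]pyrrolidine (20 mol%), 2,6-lutidine (1.1 equiv), CH2Cl2, 0 °C → rt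
Reagents that add atoms: none
Why: Michael-initiated ring closure under iminium–enamine catalysis, in which the bromo keto ester enolate adds to the β-carbon of the (E)-iminium ion on the face away from the CPh2OSiMe3 group (this sets the aryl-bearing carbon), the enamine displaces bromide in a 3-exo-tet closure that places formyl trans to aryl, and the bulky aroyl group is expected on the side of the small formyl group.

Step 7
Reactants: 8 formylcyclopropane keto ester
Product: 9 allyl (1R,2S,3R)-1-[2,4-bis(benzyloxy)benzoyl]-2-[2,4-bis(benzyloxy)phenyl]-3-(hydroxymethyl)cyclopropane-1-carboxylate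
Conditions: NaBH4, THF/MeOH, −40 °C
Reagents that add atoms: none
Why: Chemoselective borohydride reduction, since the aldehyde reacts far faster than the hindered electron-rich aryl ketone or the ester at low temperature and no stereocentre is touched.

Step 8
Reactants: 9 hydroxymethylcyclopropane keto ester
Product: 10 allyl (1R,2S,3R)-1-[2,4-bis(benzyloxy)benzoyl]-2-[2,4-bis(benzyloxy)phenyl]-3-(tert-butyldimethylsilyloxymethyl)cyclopropane-1-carboxylate
Conditions: TBSCl, imidazole, CH2Cl2, 0 °C → rt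
Reagents that add atoms: tert-butyldimethylsilyl chloride, CC(C)(C)[Si](C)(C)Cl
Why: Imidazole-promoted silylation of the primary alcohol, which also draws any lactol formed with the cis aroyl group back to the open form.

Step 9
Reactants: 10 silyloxymethyl cyclopropane keto ester; 11 4-(benzyloxy)benzaldehyde
Product: 13 allyl (2R,3R,4R,5R)-4-[2,4-bis(benzyloxy)benzoyl]-2-[2,4-bis(benzyloxy)phenyl]-5-[4-(benzyloxy)phenyl]-3-(tert-butyldimethylsilyloxymethyl)tetrahydrofuran-4-carboxylate, via oxocarbenium enolate 12 (not isolated)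
Conditions: Sn(OTf)2 (10 mol%), 11 (3 equiv), 4 Å MS, CH2Cl2, −30 °C
Reagents that add atoms: none
Why: Sn(OTf)2 binds the two carbonyl groups on C1 of 10 as a chelate, the carbonyl oxygen of 11 attacks the benzylic donor carbon from the side opposite to the breaking C1–C2 bond (O1–C2, SN2-like), and the tin enolate of zwitterion 12 then adds to the oxocarbenium carbon (C4–C5). The closest known reaction type is the Lewis-acid-catalysed (3+2) annulation of donor–acceptor cyclopropanes with aldehydes, which gives 2,5-cis-tetrahydrofurans with inversion at the donor carbon. The single ring closes in a 5-endo-trig mode at the C=O+ bond (O1 and C5 both end up in the ring; enolexo at the enolate), a mode that is usual for oxocarbenium ions despite its formal disfavour. C2 is set by the inversion, which turns the trans aryl/CH2OSi relation of 10 into the cis C2/C3 relation; C3 is carried over unchanged; C5 is set by an envelope transition state with the (E)-oxocarbenium aryl and the C2 aryl both pseudo-equatorial and hence cis; C4 should place the larger aroyl group anti to the C3 and C5 substituents and is erased in step 10. The step needs opening at the aryl-bearing carbon only, which the lone donor group secures, and an invertive course without a free benzylic cation, which the low temperature, the mild Lewis acid and the excess of an electron-rich, strongly nucleophilic aldehyde serve. The same condition shuts off the Cloke–Wilson rearrangement, because the aroyl oxygen cannot reach the rear side of the donor carbon.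

Step 10
Reactants: 13 tetrahydrofuran keto allyl ester
Product: 15 (2R,3R,4S,5S)-4-[2,4-bis(benzyloxy)benzoyl]-2-[2,4-bis(benzyloxy)phenyl]-5-[4-(benzyloxy)phenyl]-3-(tert-butyldimethylsilyloxymethyl)tetrahydrofuran, via beta-keto acid 14 (not isolated)
Conditions: Pd(PPh3)4 (5 mol%), morpholine (3 equiv), THF, rt → 40 °C; then DBU (0.2 equiv), rt
Reagents that add atoms: none
Why: Tsuji-type deallylation–decarboxylation, in which zerovalent palladium ionises the allyl ester, morpholine takes up the allyl group, acid 14 loses CO2, and DBU-mediated enolisation lets C4 settle under thermodynamic control with aroyl trans to both neighbours, while loss of O1 from C5 is stereoelectronically poor (reverse of a 5-endo-trig closure).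

Step 11
Reactants: 15 silyl ether ketone
Product: 16 (2R,3R,4S,5S)-4-[2,4-bis(benzyloxy)benzoyl]-2-[2,4-bis(benzyloxy)phenyl]-5-[4-(benzyloxy)phenyl]-3-(hydroxymethyl)tetrahydrofuran
Conditions: Bu4NF, AcOH, THF, 0 °C → rt
Reagents that add atoms: none
Why: Fluoride-induced cleavage of the primary silyl ether, buffered with acetic acid so that the β-alkoxy ketone is not exposed to strongly basic fluoride or alkoxide.

Step 12
Reactants: 16 primary alcohol
Product: 17 (2R,3S,4S,5S)-4-[2,4-bis(benzyloxy)benzoyl]-2-[2,4-bis(benzyloxy)phenyl]-5-[4-(benzyloxy)phenyl]tetrahydrofuran-3-carbaldehyde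
Conditions: Dess–Martin periodinane, NaHCO3, CH2Cl2, 0 °C
Reagents that add atoms: none
Why: Dess–Martin oxidation under bicarbonate buffer gives the aldehyde under neutral non-enolising conditions, so that C3 and C4 keep their configuration.

Step 13
Reactants: 17 tetrahydrofuran-3-carbaldehyde; 18 4-(benzyloxy)phenylmagnesium bromide
Product: 19 (2R,3R,4S,5S)-4-[2,4-bis(benzyloxy)benzoyl]-2-[2,4-bis(benzyloxy)phenyl]-5-[4-(benzyloxy)phenyl]-3-{(R)-[4-(benzyloxy)phenyl](hydroxy)methyl}tetrahydrofuran
Conditions: 18 (1.2 equiv), THF, −78 °C; aq. NH4Cl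
Reagents that add atoms: none
Why: Grignard 1,2-addition, in which the aldehyde reacts much faster than the hindered aryl ketone at −78 °C, the carbinol centre is drawn as the Felkin–Anh product of attack anti to the C2 branch, and either epimer serves because CL is set again in step 14.

Step 14
Reactants: 19 linker carbinol
Product: 21 [2,4-bis(benzyloxy)phenyl]{4-[2,4-bis(benzyloxy)phenyl]-2,6-bis[4-(benzyloxy)phenyl]-3-oxabicyclo[3.1.0]hexan-1-yl}methanone (bicycle C1 = C4; C2 = C5; C4 = C2; C5 = C3; C6 = CL; C6 aryl exo; both ring aryl groups cis to the cyclopropane), via benzylic chloride 20 (not isolated)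
Conditions: MsCl, Et3N, CH2Cl2, −20 °C; crude 20, LiN(SiMe3)2, THF, −78 → −20 °C
Reagents that add atoms: methanesulfonyl chloride, CS(=O)(=O)Cl (supplies the chlorine of 20; no atom of it stays in 21)
Why: Mesylation with in situ chloride displacement followed by the classical γ-halo ketone to cyclopropyl ketone closure (intramolecular enolate alkylation, 3-exo-tet), in which C4 can bond to CL only on the face that carries the side chain, and the configurationally labile p-alkoxybenzylic chloride funnels through the epimer whose invertive closure puts the CL aryl exo, the endo site being blocked by the C2 and C5 aryl groups.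

Step 15
Reactants: 22 (+)-afzelechin
Product: 23 5,7,4'-tri-O-benzyl-(+)-afzelechin
Conditions: BnBr (3.3 equiv), K2CO3, DMF, rt, Ar
Reagents that add atoms: benzyl bromide, BrCc1ccccc1
Why: Williamson etherification under weak base, in which only the three phenols are ionised, the secondary 3-OH stays free, and room temperature under argon avoids base-induced epimerisation at C2 of the flavan.

Step 16
Reactants: 21 fused aroylcyclopropane (2.3 equiv); 23 5,7,4'-tri-O-benzyl-(+)-afzelechin
Product: 25 pentadeca-O-benzyl ether of the target (both arms on ring A; linker centres S; 3-OH free), via C8 monoadduct 24 (not isolated)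
Conditions: Sc(OTf)3 (20 mol%), 4 Å MS, CH2Cl2, −20 → 0 °C; then DBU (cat.), rt
Reagents that add atoms: none
Why: Friedel–Crafts-type homo-Michael opening of a donor–acceptor cyclopropane by an electron-rich arene, in which Sc(OTf)3 is held by the ketone and its ortho benzyloxy oxygen, C8 and then C6 of ring A (the only free positions, each ortho or para to three oxygen atoms) attack CL opposite to the C4–CL bond so that inversion of the exo-aryl cyclopropane sets both linker centres as in the target, and the C4 enolates are reprotonated under DBU equilibration trans to both neighbours.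

Step 17
Reactants: 25 pentadeca-O-benzyl ether
Product: 26 CNP0225367.3 (target)
Conditions: H2 (1 atm), Pd(OH)2/C, THF/MeOH, rt
Reagents that add atoms: none
Why: Catalytic hydrogenolysis, in which aryl benzyl ethers are cleaved at ambient pressure faster than the ring benzylic C–O bonds of the tetrahydrofurans and the flavan or the vinylogous-ester-like aryl ketones, and no stereocentre is touched.

**Compound list**
1 | 2,4-dihydroxybenzaldehyde | O=Cc1ccc(O)cc1O | starting material
2 | 2,4-bis(benzyloxy)benzaldehyde | O=Cc1ccc(OCc2ccccc2)cc1OCc1ccccc1 | intermediate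
3 | (E)-3-[2,4-bis(benzyloxy)phenyl]prop-2-enal | O=C/C=C/c1ccc(OCc2ccccc2)cc1OCc1ccccc1 | intermediate
4 | 2',4'-dihydroxyacetophenone | CC(=O)c1ccc(O)cc1O | starting material
5 | 2',4'-bis(benzyloxy)acetophenone | CC(=O)c1ccc(OCc2ccccc2)cc1OCc1ccccc1 | intermediate
6 | allyl 3-[2,4-bis(benzyloxy)phenyl]-3-oxopropanoate | C=CCOC(=O)CC(=O)c1ccc(OCc2ccccc2)cc1OCc1ccccc1 | intermediate
7 | allyl 2-bromo-3-[2,4-bis(benzyloxy)phenyl]-3-oxopropanoate (racemic) | C=CCOC(=O)C(Br)C(=O)c1ccc(OCc2ccccc2)cc1OCc1ccccc1 | intermediate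
8 | allyl (1R,2S,3R)-1-aroyl-2-aryl-3-formylcyclopropane-1-carboxylate (aryl/formyl trans; aroyl/formyl cis) | O=C(c1ccc(OCc9ccccc9)cc1OCc9ccccc9)[C@]1(C(=O)OCC=C)[C@H](C=O)[C@H]1c1ccc(OCc9ccccc9)cc1OCc9ccccc9 | intermediate
9 | 3-hydroxymethyl analogue of 8 | O=C(c1ccc(OCc9ccccc9)cc1OCc9ccccc9)[C@]1(C(=O)OCC=C)[C@H](CO)[C@H]1c1ccc(OCc9ccccc9)cc1OCc9ccccc9 | intermediate
10 | 3-(tert-butyldimethylsilyloxymethyl) analogue of 8 (key-step precursor) | O=C(c1ccc(OCc9ccccc9)cc1OCc9ccccc9)[C@]1(C(=O)OCC=C)[C@H](CO[Si](C)(C)C(C)(C)C)[C@H]1c1ccc(OCc9ccccc9)cc1OCc9ccccc9 | intermediate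
11 | 4-(benzyloxy)benzaldehyde | O=Cc1ccc(OCc2ccccc2)cc1 | starting material
12 | ring-opened oxocarbenium/keto ester enolate zwitterion (drawn without tin; C2 already inverted) | [O-]C(c1ccc(OCc9ccccc9)cc1OCc9ccccc9)=C(C(=O)OCC=C)[C@H](CO[Si](C)(C)C(C)(C)C)[C@H](c1ccc(OCc9ccccc9)cc1OCc9ccccc9)[O+]=Cc1ccc(OCc9ccccc9)cc1 | intermediate
13 | 2,5-cis-diaryl tetrahydrofuran keto allyl ester (C2 aryl, C3 side chain, C5 aryl and ester on one face; aroyl on the other) | O=C(c1ccc(OCc9ccccc9)cc1OCc9ccccc9)[C@@]1(C(=O)OCC=C)[C@H](CO[Si](C)(C)C(C)(C)C)[C@H](c2ccc(OCc9ccccc9)cc2OCc9ccccc9)O[C@@H]1c1ccc(OCc9ccccc9)cc1 | intermediate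
14 | β-keto acid from 13 | O=C(c1ccc(OCc9ccccc9)cc1OCc9ccccc9)[C@@]1(C(=O)O)[C@H](CO[Si](C)(C)C(C)(C)C)[C@H](c2ccc(OCc9ccccc9)cc2OCc9ccccc9)O[C@@H]1c1ccc(OCc9ccccc9)cc1 | intermediate
15 | (2R,3R,4S,5S) ketone silyl ether (aroyl trans to C3 and C5 substituents) | O=C(c1ccc(OCc9ccccc9)cc1OCc9ccccc9)[C@H]1[C@H](CO[Si](C)(C)C(C)(C)C)[C@H](c2ccc(OCc9ccccc9)cc2OCc9ccccc9)O[C@@H]1c1ccc(OCc9ccccc9)cc1 | intermediate
16 | primary alcohol from 15 | O=C(c1ccc(OCc9ccccc9)cc1OCc9ccccc9)[C@H]1[C@H](CO)[C@H](c2ccc(OCc9ccccc9)cc2OCc9ccccc9)O[C@@H]1c1ccc(OCc9ccccc9)cc1 | intermediate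
17 | tetrahydrofuran-3-carbaldehyde | O=C(c1ccc(OCc9ccccc9)cc1OCc9ccccc9)[C@H]1[C@H](C=O)[C@H](c2ccc(OCc9ccccc9)cc2OCc9ccccc9)O[C@@H]1c1ccc(OCc9ccccc9)cc1 | intermediate
18 | 4-(benzyloxy)phenylmagnesium bromide | Br[Mg]c1ccc(OCc2ccccc2)cc1 | starting material
19 | linker carbinol (R at CL) | O=C(c1ccc(OCc9ccccc9)cc1OCc9ccccc9)[C@H]1[C@H]([C@H](c2ccc(OCc9ccccc9)cc2)O)[C@H](c2ccc(OCc9ccccc9)cc2OCc9ccccc9)O[C@@H]1c1ccc(OCc9ccccc9)cc1 | intermediate
20 | linker chloride (S at CL; labile) | O=C(c1ccc(OCc9ccccc9)cc1OCc9ccccc9)[C@H]1[C@H]([C@@H](c2ccc(OCc9ccccc9)cc2)Cl)[C@H](c2ccc(OCc9ccccc9)cc2OCc9ccccc9)O[C@@H]1c1ccc(OCc9ccccc9)cc1 | intermediate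
21 | 1-aroyl-6-exo-aryl-2,4-diaryl-3-oxabicyclo[3.1.0]hexane (C4–CL bond closed) | O=C(c1ccc(OCc9ccccc9)cc1OCc9ccccc9)[C@]12[C@@H](c3ccc(OCc9ccccc9)cc3)O[C@@H](c3ccc(OCc9ccccc9)cc3OCc9ccccc9)[C@H]1[C@@H]2c1ccc(OCc9ccccc9)cc1 | intermediate
22 | (+)-afzelechin (2R,3S) | Oc1cc(O)c2c(c1)O[C@H](c1ccc(O)cc1)[C@@H](O)C2 | starting material
23 | 5,7,4'-tri-O-benzyl-(+)-afzelechin | c1(OCc9ccccc9)cc(OCc9ccccc9)c2c(c1)O[C@H](c1ccc(OCc9ccccc9)cc1)[C@@H](O)C2 | intermediate
24 | C8 monoadduct of 23 with one arm | c1(OCc9ccccc9)cc(OCc9ccccc9)c2c(c1[C@H](c4ccc(OCc9ccccc9)cc4)[C@H]4[C@H](C(=O)c5ccc(OCc9ccccc9)cc5OCc9ccccc9)[C@@H](c5ccc(OCc9ccccc9)cc5)O[C@H]4c4ccc(OCc9ccccc9)cc4OCc9ccccc9)O[C@H](c1ccc(OCc9ccccc9)cc1)[C@@H](O)C2 | intermediate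
25 | pentadeca-O-benzyl ether of the target | O=C(c1ccc(OCc9ccccc9)cc1OCc9ccccc9)[C@H]1[C@H]([C@@H](c2ccc(OCc9ccccc9)cc2)c2c(OCc9ccccc9)c3c(c([C@H](c4ccc(OCc9ccccc9)cc4)[C@H]4[C@H](C(=O)c5ccc(OCc9ccccc9)cc5OCc9ccccc9)[C@@H](c5ccc(OCc9ccccc9)cc5)O[C@H]4c4ccc(OCc9ccccc9)cc4OCc9ccccc9)c2OCc9ccccc9)O[C@H](c2ccc(OCc9ccccc9)cc2)[C@@H](O)C3)[C@H](c2ccc(OCc9ccccc9)cc2OCc9ccccc9)O[C@@H]1c1ccc(OCc9ccccc9)cc1 | intermediate
26 | CNP0225367.3 | O=C(c1ccc(O)cc1O)[C@H]1[C@H]([C@@H](c2ccc(O)cc2)c2c(O)c3c(c([C@H](c4ccc(O)cc4)[C@H]4[C@H](C(=O)c5ccc(O)cc5O)[C@@H](c5ccc(O)cc5)O[C@H]4c4ccc(O)cc4O)c2O)O[C@H](c2ccc(O)cc2)[C@@H](O)C3)[C@H](c2ccc(O)cc2O)O[C@@H]1c1ccc(O)cc1 | target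

Total step count: 17. Longest linear sequence: 14 steps (from 4: steps 3–14, 16, 17).

**Steps most likely to fail**

Risk 1, step 16: the C4–CL bond may ionise to a free benzylic cation before the arene arrives. That would erode the inversion at CL and open the way to Cloke–Wilson rearrangement to a fused dihydrofuran. The second alkylation at C6, flanked by two benzyloxy groups, may also be too slow, and Lewis-acid opening of the C2–O1 bond is a further drain. Fallback: give up protection of the nucleophile and use the free phloroglucinol-type ring A, which is smaller and far more nucleophilic, as in the acid-catalysed twofold C8/C6 alkylation of free flavan-3-ols. The fallback sets out from 21 and 22. One equivalent of 21 with 22 (Sc(OTf)3, THF/CH2Cl2, −20 °C) should give the hexa-O-benzyl C8 monoadduct F1. A second equivalent should give the dodeca-O-benzyl 6,8-bisadduct F2. Hydrogenolysis as in step 17 brings F2 back to the route at 26.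

Risk 2, step 9: the very electron-rich cyclopropane may ionise before the aldehyde attacks. This would cause epimerisation at the donor carbon (loss of the cis C2/C3 relation) and Cloke–Wilson rearrangement through the aroyl oxygen. Fallback: exchange the keto ester acceptor for the malonate pair, the best documented acceptor for this annulation, which has no acyl oxygen that can rearrange, and install the aroyl group afterwards.
- The fallback sets out from 3 and returns at 15.
- Enal 3 and dimethyl bromomalonate under the conditions of step 6 should give dimethyl (2S,3R)-2-[2,4-bis(benzyloxy)phenyl]-3-formylcyclopropane-1,1-dicarboxylate F3.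
- NaBH4 gives the hydroxymethyl diester F4, which is silylated at once to the silyl ether diester F5.
- Annulation with 11 (Sn(OTf)2 or AlCl3) gives the tetrahydrofuran-4,4-dicarboxylate F6.
- Krapcho demethoxycarbonylation (LiCl, wet DMSO, heat) leaves the C4 monoester F7, trans to both neighbours.
- MeNH(OMe)·HCl with i-PrMgCl converts it into the Weinreb amide F8.
- 2,4-Bis(benzyloxy)phenyllithium F9 (from 1-bromo-2,4-bis(benzyloxy)benzene and n-BuLi) then gives ketone 15.

Risk 3, step 14: loss of HCl toward the C3=CL styrene, O-alkylation of the enolate to the fused dihydrofuran, or solvolysis of the labile chloride during handling may outrun the 3-exo-tet closure. Fallback: let loss of CO2, rather than an amide base, make the C4 enolate.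
- The fallback sets out from 13 and returns at 21.
- The silyl group of 13 is removed with HF·pyridine to give the hydroxy keto ester F10.
- F10 is oxidised at once (Dess–Martin periodinane) to the aldehyde keto ester F11, before it can lactonise.
- Addition of 18 gives an alkoxide that closes on the cis allyl ester to the α-aroyl-γ-aryl-γ-butyrolactone F12.
- LiI in DMF then opens the lactone at its benzylic C–O bond, the β-keto carboxylate loses CO2 and the enolate displaces iodide. This is the known halide-induced ring contraction of α-acyl-γ-butyrolactones to acylcyclopropanes, and it gives 21 with the aryl group again exo.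

**Further compounds**
F1 | step 16 | hexa-O-benzyl C8 monoadduct of free (+)-afzelechin | Oc1cc(O)c2c(c1[C@H](c4ccc(OCc9ccccc9)cc4)[C@H]4[C@H](C(=O)c5ccc(OCc9ccccc9)cc5OCc9ccccc9)[C@@H](c5ccc(OCc9ccccc9)cc5)O[C@H]4c4ccc(OCc9ccccc9)cc4OCc9ccccc9)O[C@H](c1ccc(O)cc1)[C@@H](O)C2
F2 | step 16 | dodeca-O-benzyl 6,8-bisadduct of free (+)-afzelechin | O=C(c1ccc(OCc9ccccc9)cc1OCc9ccccc9)[C@H]1[C@H]([C@@H](c2ccc(OCc9ccccc9)cc2)c2c(O)c3c(c([C@H](c4ccc(OCc9ccccc9)cc4)[C@H]4[C@H](C(=O)c5ccc(OCc9ccccc9)cc5OCc9ccccc9)[C@@H](c5ccc(OCc9ccccc9)cc5)O[C@H]4c4ccc(OCc9ccccc9)cc4OCc9ccccc9)c2O)O[C@H](c2ccc(O)cc2)[C@@H](O)C3)[C@H](c2ccc(OCc9ccccc9)cc2OCc9ccccc9)O[C@@H]1c1ccc(OCc9ccccc9)cc1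
F3 | step 9 | dimethyl (2S,3R)-2-[2,4-bis(benzyloxy)phenyl]-3-formylcyclopropane-1,1-dicarboxylate | COC(=O)C1(C(=O)OC)[C@H](C=O)[C@H]1c1ccc(OCc9ccccc9)cc1OCc9ccccc9
F4 | step 9 | hydroxymethyl diester | COC(=O)C1(C(=O)OC)[C@H](CO)[C@H]1c1ccc(OCc9ccccc9)cc1OCc9ccccc9
F5 | step 9 | silyl ether diester | COC(=O)C1(C(=O)OC)[C@H](CO[Si](C)(C)C(C)(C)C)[C@H]1c1ccc(OCc9ccccc9)cc1OCc9ccccc9
F6 | step 9 | tetrahydrofuran-4,4-dicarboxylate | COC(=O)C1(C(=O)OC)[C@H](CO[Si](C)(C)C(C)(C)C)[C@H](c2ccc(OCc9ccccc9)cc2OCc9ccccc9)O[C@@H]1c1ccc(OCc9ccccc9)cc1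
F7 | step 9 | C4 monoester (trans to C3 and C5 substituents) | COC(=O)[C@H]1[C@H](CO[Si](C)(C)C(C)(C)C)[C@H](c2ccc(OCc9ccccc9)cc2OCc9ccccc9)O[C@@H]1c1ccc(OCc9ccccc9)cc1
F8 | step 9 | Weinreb amide | CON(C)C(=O)[C@H]1[C@H](CO[Si](C)(C)C(C)(C)C)[C@H](c2ccc(OCc9ccccc9)cc2OCc9ccccc9)O[C@@H]1c1ccc(OCc9ccccc9)cc1
F9 | step 9 | 2,4-bis(benzyloxy)phenyllithium | [Li]c1ccc(OCc2ccccc2)cc1OCc1ccccc1
F10 | step 14 | hydroxy keto ester | O=C(c1ccc(OCc9ccccc9)cc1OCc9ccccc9)[C@@]1(C(=O)OCC=C)[C@H](CO)[C@H](c2ccc(OCc9ccccc9)cc2OCc9ccccc9)O[C@@H]1c1ccc(OCc9ccccc9)cc1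
F11 | step 14 | aldehyde keto ester | O=C(c1ccc(OCc9ccccc9)cc1OCc9ccccc9)[C@@]1(C(=O)OCC=C)[C@H](C=O)[C@H](c2ccc(OCc9ccccc9)cc2OCc9ccccc9)O[C@@H]1c1ccc(OCc9ccccc9)cc1
F12 | step 14 | α-aroyl-γ-aryl-γ-butyrolactone cis-fused at C3–C4 (CL aryl exo) | O=C(c1ccc(OCc9ccccc9)cc1OCc9ccccc9)[C@@]12C(=O)O[C@@H](c3ccc(OCc9ccccc9)cc3)[C@@H]1[C@H](c3ccc(OCc9ccccc9)cc3OCc9ccccc9)O[C@@H]2c1ccc(OCc9ccccc9)cc1
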